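**Plan**
- Ring A of the target is numbered C1 (OH), C2 (Br), C3, C4 (Br), C5, C6 (O-aryl); ring B is the 2,4-dibromophenyl group and is bought as the phenol.
- Retrosynthesis: the two C–Br bonds of ring A are cut first (C4–Br back to C4–H, C2–Br back to C2–CO2H), then ring A itself at C5–C6 and C2–C3, and last the CH2–OAr ether bond.
- Enabling feature: C6 (OAr), C1 (OH) and C2 (Br) are contiguous and map onto C4, C3 and C2 of a 4-aryloxyacetoacetate, whose ester carbon holds the place of the C2 bromine; C3–C5 are a malondialdehyde unit.
- Forward: Williamson ether formation, two silylations to a 1,3-bis(silyloxy)diene, formal [3+3] cyclocondensation that closes ring A (the only ring formed), saponification, then one bromination that puts Br on C4 and exchanges CO2H for Br at C2.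
- Stereochemistry: the target has no stereocentre and no stereogenic double bond, so nothing has to be controlled.

Key step: step 4

Remark on the chemistry: the silyl enol ethers and the non-aromatic annulation intermediates are written without alkene or stereo descriptors, because they are expected as mixtures and all of these elements disappear when ring A aromatises.

**Step 1**
Reactants: 1 2,4-dibromophenol; 2 methyl 4-chloro-3-oxobutanoate (methyl 4-chloroacetoacetate)
Product: 3 methyl 4-(2,4-dibromophenoxy)-3-oxobutanoate
Conditions: NaH (2.2 equiv), THF, 0 °C → 60 °C; then 1 M HCl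
Reagents that add atoms: none
Why: Williamson ether synthesis (SN2 at the primary chloride), in which the second equivalent of NaH holds the β-ketoester as its enolate so that it should not self-condense while the phenoxide displaces chloride, a reaction well known for 4-chloroacetoacetates with alkoxides and phenoxides.

**Step 2**
Reactants: 3 methyl 4-(2,4-dibromophenoxy)-3-oxobutanoate
Product: 4 methyl 4-(2,4-dibromophenoxy)-3-(trimethylsilyloxy)but-2-enoate (mainly Z expected, geometry immaterial)
Conditions: Me3SiCl (1.5 equiv), Et3N (1.6 equiv), toluene, 20 °C, 48–72 h; filtration under argon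
Reagents that add atoms: chlorotrimethylsilane, C[Si](C)(C)Cl
Why: Silyl enol ether formation by amine-mediated O-silylation of the β-ketoester enol should give the conjugated 3-silyloxy-2-enoate, the usual first stage toward 1,3-bis(silyloxy)dienes, and the water-free work-up protects the hydrolytically labile product.

**Step 3**
Reactants: 4 methyl 4-(2,4-dibromophenoxy)-3-(trimethylsilyloxy)but-2-enoate
Product: 6 bis-silyl diene 4-(2,4-dibromophenoxy)-1-methoxy-1,3-bis(trimethylsilyloxy)buta-1,3-diene, via lithium dienolate 5 (not isolated)
Conditions: LiN(iPr)2 (1.05 equiv), THF, −78 °C, 1 h; Me3SiCl (1.2 equiv), −78 → 20 °C; hexane, filtration under argon, used crude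
Reagents that add atoms: chlorotrimethylsilane, C[Si](C)(C)Cl; lithium diisopropylamide, [Li+].CC(C)[N-]C(C)C (its lithium appears in 5 only)
Why: Kinetic γ-deprotonation of the vinylogous ester gives the extended dienolate 5, which Me3SiCl should trap on the ester oxygen (silyl ketene acetal formation); a lithium amide does not exchange aryl bromides, and with 1.05 equiv at −78 °C the much more acidic γ-CH2 should be removed before any aryl C–H.

**Step 4**
Reactants: 6 4-(2,4-dibromophenoxy)-1-methoxy-1,3-bis(trimethylsilyloxy)buta-1,3-diene (1.3 equiv); 7 1,1,3,3-tetramethoxypropane
Product: 10 methyl 3-(2,4-dibromophenoxy)-2-hydroxybenzoate, via open-chain Mukaiyama adduct 8 (not isolated), via dimethoxycyclohexanone ester 9 (not isolated)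
Conditions: Me3SiOTf (0.3 equiv), CH2Cl2, −78 → 20 °C, 16 h; then 10% aq. HCl, 20 °C
Reagents that add atoms: none
Why: Me3SiOTf ionises one acetal of 7 to a methoxycarbenium ion, and the terminal, aryloxy-bearing carbon of diene 6 (the most nucleophilic site of a 1,3-bis(silyloxy)diene) attacks it in a vinylogous Mukaiyama aldol-type addition that forms C5–C6 and leaves the silylated β-ketoester 8. Ionisation of the second acetal then lets C2 of that β-ketoester unit close ring A by an intramolecular Mukaiyama aldol-type addition (C2–C3) to cyclohexanone 9; with the enol double bond of 8 inside the forming ring and the oxocarbenium C=O outside it, this is a 6-(enolendo)-exo-trig closure, a favoured mode. Both methoxy groups of 9 lie β to a carbonyl group, so two eliminations of methanol and enolisation, completed by the aqueous HCl, should give the aromatic salicylate 10; each C–C bond formation releases Me3SiOTf again, which is why a substoichiometric amount should suffice. The closest known reaction type is the formal [3+3] cyclocondensation of 1,3-bis(silyloxy)-1,3-dienes with 1,3-dielectrophiles such as 3-silyloxyenones and malondialdehyde bis(acetals), a standard route to salicylates. No stereocentre is set, since the sp3 centres of 8 and 9 and all enol ether geometries are erased on aromatisation. The selectivity needed is constitutional and is secured by the substrates: 7 is symmetrical and the three diene carbons enter the ring in fixed order, so the OH must end between the ester carbon (C2) and the aryloxy carbon (C6), while C- over O-attack and cyclisation over a second intermolecular addition are favoured by low temperature and by the intramolecular second step.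

**Step 5**
Reactants: 10 methyl 3-(2,4-dibromophenoxy)-2-hydroxybenzoate
Product: 11 3-(2,4-dibromophenoxy)-2-hydroxybenzoic acid
Conditions: LiOH·H2O (5 equiv), THF–MeOH–H2O (2:1:1), 60 °C; then 1 M HCl to pH 1
Reagents that add atoms: lithium hydroxide, [Li+].[OH-]
Why: Saponification (acyl substitution by hydroxide) of the methyl ester, run with excess base and warming because the salicylate phenoxide slows the attack; the diaryl ether and the aryl bromides should be inert to aqueous hydroxide at this temperature.

**Step 6**
Reactants: 11 3-(2,4-dibromophenoxy)-2-hydroxybenzoic acid
Product: 13 2,4-dibromo-6-(2,4-dibromophenoxy)phenol (the target), via para-bromo acid 12 (not isolated)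
Conditions: Br2 (2.1 equiv), AcOH–H2O (3:1), 20 → 55 °C
Reagents that add atoms: bromine, BrBr
Why: Electrophilic aromatic bromination directed by the free phenol should first take the open para position (C4) to give 12, after which the second equivalent attacks the only remaining ortho carbon ipso and CO2 is lost (bromodecarboxylation, as in the classical conversion of salicylic acid into 2,4,6-tribromophenol by bromine water), while the limited amount of bromine should spare the less activated C3, C5 and ring B positions.

**Compound list**
1 | 2,4-dibromophenol | Oc1ccc(Br)cc1Br | starting material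
2 | methyl 4-chloro-3-oxobutanoate | COC(=O)CC(=O)CCl | starting material
3 | methyl 4-(2,4-dibromophenoxy)-3-oxobutanoate | COC(=O)CC(=O)COc1ccc(Br)cc1Br | intermediate
4 | methyl 4-(2,4-dibromophenoxy)-3-(trimethylsilyloxy)but-2-enoate | COC(=O)C=C(O[Si](C)(C)C)COc1ccc(Br)cc1Br | intermediate
5 | lithium 4-(2,4-dibromophenoxy)-1-methoxy-3-(trimethylsilyloxy)buta-1,3-dien-1-olate (not isolated) | [Li+].COC([O-])=CC(O[Si](C)(C)C)=COc1ccc(Br)cc1Br | intermediate
6 | 4-(2,4-dibromophenoxy)-1-methoxy-1,3-bis(trimethylsilyloxy)buta-1,3-diene | COC(O[Si](C)(C)C)=CC(O[Si](C)(C)C)=COc1ccc(Br)cc1Br | intermediate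
7 | 1,1,3,3-tetramethoxypropane | COC(OC)CC(OC)OC | starting material
8 | methyl 4-(2,4-dibromophenoxy)-5,7,7-trimethoxy-3-(trimethylsilyloxy)hept-2-enoate (mixture of diastereomers, not isolated) | COC(=O)C=C(O[Si](C)(C)C)C(Oc1ccc(Br)cc1Br)C(OC)CC(OC)OC | intermediate
9 | methyl 3-(2,4-dibromophenoxy)-4,6-dimethoxy-2-oxocyclohexane-1-carboxylate (mixture of diastereomers, not isolated) | COC(=O)C1C(OC)CC(OC)C(Oc2ccc(Br)cc2Br)C1=O | intermediate
10 | methyl 3-(2,4-dibromophenoxy)-2-hydroxybenzoate | COC(=O)c1cccc(Oc2ccc(Br)cc2Br)c1O | intermediate
11 | 3-(2,4-dibromophenoxy)-2-hydroxybenzoic acid | OC(=O)c1cccc(Oc2ccc(Br)cc2Br)c1O | intermediate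
12 | 5-bromo-3-(2,4-dibromophenoxy)-2-hydroxybenzoic acid (not isolated) | OC(=O)c1cc(Br)cc(Oc2ccc(Br)cc2Br)c1O | intermediate
13 | 2,4-dibromo-6-(2,4-dibromophenoxy)phenol | Oc1c(Br)cc(Br)cc1Oc1ccc(Br)cc1Br | target

**Count and risks**
Total step count: 6. Longest linear sequence: 6 steps (1 and 2 to 13).

Most likely to fail, in this order:

Step 4. The diene may lose its silyl groups to traces of acid or water faster than it adds to the carbenium ion. The first adduct may also react with a second acetal intermolecularly, or lose methanol only partly, so that ring closure and aromatisation stay incomplete. The fallback gives up the benzannulation and buys ring A with both bromines in place; it sets out from 1 and comes back at 13. Nucleophilic aromatic substitution of fluoride in commercial 2,4-dibromo-6-fluorobenzaldehyde by the phenoxide of 1 (K2CO3, DMF, 90 °C) would give 2,4-dibromo-6-(2,4-dibromophenoxy)benzaldehyde F1. Baeyer–Villiger (Dakin-type) oxidation with mCPBA in CH2Cl2 would give 2,4-dibromo-6-(2,4-dibromophenoxy)phenyl formate F2, which K2CO3 in MeOH would cleave in the same flask to 13.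

Step 6. Bromination may halt after para substitution if ipso attack at the carboxyl-bearing carbon is slow, or it may run on to C3, C5 or ring B (over-bromination). The fallback separates loss of CO2 from halogenation; it sets out from 11 and comes back at 13. Copper-free thermal protodecarboxylation of the salicylic acid (quinoline, about 195 °C) would give 2-(2,4-dibromophenoxy)phenol F3. Bromination ortho and para to the hydroxyl group with Br2 (2.0 equiv, AcOH, 15 °C) would then give 13.

Step 3. The amide base may metalate ring B at the acidified position between the two bromines, silylation may occur on carbon, or the diene may hydrolyse during isolation. The fallback changes the enolisation manifold from a lithium amide to amine and silyl triflate, so that no strong base meets the bromoarene; it sets out from 3 and comes back at 6. Treatment of the β-ketoester with Me3SiOTf (2.2 equiv) and Et3N (2.5 equiv) in Et2O at 0 → 20 °C would silylate both enol oxygens in one operation, bypassing 4 and 5.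

**Further compounds**
F1 | step 4 | 2,4-dibromo-6-(2,4-dibromophenoxy)benzaldehyde | O=Cc1c(Br)cc(Br)cc1Oc1ccc(Br)cc1Br
F2 | step 4 | 2,4-dibromo-6-(2,4-dibromophenoxy)phenyl formate | O=COc1c(Br)cc(Br)cc1Oc1ccc(Br)cc1Br
F3 | step 6 | 2-(2,4-dibromophenoxy)phenol | Oc1ccccc1Oc1ccc(Br)cc1Br
F0 | step 3 | none | none
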